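## Retrosynthetic overview

1. Numbering (8,9-secokaurane): ring A = C1–C5, C10; ten-membered ring = C5–C6–C7–C8–C14–C13–C12–C11–C9–C10; cyclopentenone = C8, C14, C13, C16, C15 (C17 = exocyclic CH2, C20 = methyl on C10).
2. The ten-membered ring with its bridgehead enone comes from a 6→10 ring expansion: anionic oxy-Cope shift (C8–C9 broken, C12–C13 made) of a trans-decalin C9 vinyl carbinol carrying a spiro 4-methylenecyclopentene at C8. C11–OAc, C15=O and C7–OH follow from enolate hydroxylation with inversion, C15 allylic oxidation and a C7,C9-dione.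
3. The spiro ring comes from the decalin-7,9-dione by C8 vinylation (sulfoxide route), propargylation and ethene-relayed enyne metathesis.
4. Ring A is closed at C2–C3 by ring-closing metathesis with in-flask hydrogenation of a monocyclic cyclohexenone. This works because ring A is a bare trimethylene bridge (C1–C2–C3) between the quaternary carbons C10 and C4, which hang on adjacent ring B atoms C10 (sp3) and C5 (sp2). An allyl group on C10 and a 1,1-dimethylallyl group on C5 therefore meet with no stereochemical condition; C5–H is set afterwards from C10, and C10 by palladium-catalysed asymmetric allylation.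
5. Ring order: ring B (bought) → ring A (step 4) → spiro ring D (step 9) → ten-membered ring (step 15).

Key step: step 4

Remark on the chemistry: locants C1–C20 below are those of line 1; "syn" and "anti" refer to the C10 methyl group. Facial assignments in steps 7, 10, 12, 14 and 15 rest on a chair model of ring B and of the oxy-Cope transition state, not on experiment.

## Route

Step 1
Reactants: 1 3-ethoxy-2-methylcyclohex-2-en-1-one; 2 prenylmagnesium chloride
Product: 4 2-methyl-3-(2-methylbut-3-en-2-yl)cyclohex-2-en-1-one, via carbinol adduct 3 (not isolated)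
Conditions: 2 (1.3 equiv), THF, −78 → 0 °C; then 1 M HCl, 25 °C
Reagents that add atoms: water, O
Why: Stork–Danheiser enone transposition: the prenyl Grignard reagent should add to the vinylogous-ester carbonyl through its γ-carbon (allylic transposition in a six-membered transition state), which makes the C4–C5 bond with the quaternary C4 and its vinyl group in place, and aqueous acid then hydrolyses the enol ether and eliminates water.

Step 2
Reactants: 4 2-methyl-3-(2-methylbut-3-en-2-yl)cyclohex-2-en-1-one; 5 allyl chloroformate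
Product: 7 2-methyl-3-(2-methylbut-3-en-2-yl)cyclohexa-1,3-dien-1-yl prop-2-en-1-yl carbonate, via potassium dienolate 6 (not isolated)
Conditions: KN(SiMe3)2 (0.95 equiv), THF, −78 → 0 °C; then 5, −78 °C
Reagents that add atoms: none
Why: Thermodynamic enolisation (slight deficit of base, proton exchange with remaining ketone) should give the fully conjugated γ-deprotonated dienolate rather than the cross-conjugated one, and the hard chloroformate acylates it on oxygen (enol carbonate formation).

Step 3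
Reactants: 7 2-methyl-3-(2-methylbut-3-en-2-yl)cyclohexa-1,3-dien-1-yl prop-2-en-1-yl carbonate
Product: 8 (2R)-2-methyl-3-(2-methylbut-3-en-2-yl)-2-(prop-2-en-1-yl)cyclohex-3-en-1-one
Conditions: Pd2(dba)3 (2.5 mol %), (S)-t-BuPHOX (6 mol %), toluene, 25 °C
Reagents that add atoms: none
Why: Tsuji–Stoltz decarboxylative asymmetric allylic alkylation: ionisation and loss of CO2 should give a (phosphinooxazoline)palladium allyl dienolate that recombines at the α-carbon C10, so the quaternary stereocentre is set by the ligand ((S)-t-BuPHOX is expected to give the R ketone by analogy with 2-allyl-2-methylcyclohexanone), the temperature being kept at or below 25 °C so that the 1,5-diene does not undergo a Cope shift to the γ-allyl isomer.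

Step 4
Reactants: 8 (2R)-2-methyl-3-(2-methylbut-3-en-2-yl)-2-(prop-2-en-1-yl)cyclohex-3-en-1-one
Product: 10 (8aR)-5,5,8a-trimethyl-3,5,6,7,8,8a-hexahydronaphthalen-1(2H)-one, via bicyclic diene 9 (not isolated)
Conditions: second-generation Grubbs catalyst RuCl2(=CHPh)(PCy3)(H2IMes) (3 mol %), CH2Cl2, 40 °C; then H2 (5 bar), 40 °C, same flask
Reagents that add atoms: none
Why: Ring-closing olefin metathesis followed in the same flask by hydrogenation: the ruthenium alkylidene should initiate at the unhindered allyl group on C10, close a ruthenacyclobutane onto the vinyl group on C4 and expel ethene, which forms the C2=C3 bond and ring A, and under H2 the same ruthenium is converted into a hydride that saturates this disubstituted alkene. The closest known reactions are ring-closing metathesis of 1,7-dienes to cyclohexenes with allylic quaternary carbons and the tandem metathesis–hydrogenation use of ruthenium benzylidene catalysts. Ring A is closed as a six-membered ring by intramolecular [2+2] cycloaddition and cycloreversion at ruthenium, the two arms being held side by side because they sit on the adjacent ring B atoms C10 and sp2 C5. No stereocentre is created: C10 is untouched and C5 is deliberately left trigonal so that the trans ring fusion can be set in step 6 from the angular methyl. The step needs ring closure to win over oligomerisation and needs both ruthenium species to ignore the C5=C6 alkene; the two quaternary carbons C4 and C10 give a double gem-dialkyl effect for cyclisation and, flanking C5=C6, make that trisubstituted bond inert to metathesis and to homogeneous hydrogenation. In one operation the monocyclic ketone thus becomes the complete, saturated, unfunctionalised ring A of the target fused to ring B.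

Step 5
Reactants: 10 (8aR)-5,5,8a-trimethyl-3,5,6,7,8,8a-hexahydronaphthalen-1(2H)-one
Product: 11 (8aR)-5,5,8a-trimethyl-6,7,8,8a-tetrahydronaphthalene-1,3(2H,5H)-dione
Conditions: Pd(OH)2/C (5 mol %), t-BuOOH (5 equiv), K2CO3, CH2Cl2, 4 °C
Reagents that add atoms: tert-butyl hydroperoxide, CC(C)(C)OO
Why: Corey–Yu allylic oxidation: C7 is the only allylic C–H position of the C5=C6 alkene (C4 and C10 are quaternary), so the allylic peroxide and then the enone should form only there, giving the C7/C9 dione oxidation pattern.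

Step 6
Reactants: 11 (8aR)-5,5,8a-trimethyl-6,7,8,8a-tetrahydronaphthalene-1,3(2H,5H)-dione
Product: 12 (4aR,8aR)-5,5,8a-trimethyl-4a,5,6,7,8,8a-hexahydronaphthalene-1,3(2H,4H)-dione (trans ring fusion)
Conditions: H2 (4 bar), Pd/C, EtOAc, 25 °C
Reagents that add atoms: none
Why: Heterogeneous hydrogenation of the enone should deliver hydrogen to C5 from the face opposite the angular C10 methyl and the axial C4 methyl, which sets C5 (H anti to the C10 methyl, trans-decalin).

Step 7
Reactants: 12 (4aR,8aR)-5,5,8a-trimethyl-4a,5,6,7,8,8a-hexahydronaphthalene-1,3(2H,4H)-dione; 13 phenyl vinyl sulfoxide; 14 propargyl bromide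
Product: 16 (2R,4aR,8aR)-5,5,8a-trimethyl-2-[2-(phenylsulfinyl)ethyl]-2-(prop-2-yn-1-yl)-4a,5,6,7,8,8a-hexahydronaphthalene-1,3(2H,4H)-dione (propynyl anti, sulfinylethyl syn; sulfur unspecified), via Michael adduct 15 (not isolated)
Conditions: K2CO3, DMF, 13 (1.05 equiv), 60 °C; then 14 (1.5 equiv), 25 °C
Reagents that add atoms: none
Why: Michael addition of the cyclic 1,3-dione to phenyl vinyl sulfoxide (a vinyl cation equivalent) followed by C-alkylation of the 2-substituted dione: the second electrophile should approach the planar C8 enolate anti to the axial C10 methyl, which places the propynyl arm (C15, C16, C13) anti and the sulfinylethyl arm (C14) syn to that methyl and so sets C8.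

Step 8
Reactants: 16 (2R,4aR,8aR)-5,5,8a-trimethyl-2-[2-(phenylsulfinyl)ethyl]-2-(prop-2-yn-1-yl)-4a,5,6,7,8,8a-hexahydronaphthalene-1,3(2H,4H)-dione
Product: 17 (2R,4aR,8aR)-2-ethenyl-5,5,8a-trimethyl-2-(prop-2-yn-1-yl)-4a,5,6,7,8,8a-hexahydronaphthalene-1,3(2H,4H)-dione (vinyl syn)
Conditions: NaHCO3, toluene, 110 °C
Reagents that add atoms: none
Why: Thermal syn elimination of the sulfoxide should unmask the C8 vinyl group (C14) without touching the quaternary centre.

Step 9
Reactants: 17 (2R,4aR,8aR)-2-ethenyl-5,5,8a-trimethyl-2-(prop-2-yn-1-yl)-4a,5,6,7,8,8a-hexahydronaphthalene-1,3(2H,4H)-dione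
Product: 19 (1R,4a'R,8a'R)-5',5',8a'-trimethyl-4-methylidene-4a',5',6',7',8',8a'-hexahydro-1'H-spiro[cyclopent-2-ene-1,2'-naphthalene]-1',3'(4'H)-dione (spiro carbon = C8; ring-alkene carbon C14 syn), via triene 18 (not isolated)
Conditions: second-generation Grubbs catalyst RuCl2(=CHPh)(PCy3)(H2IMes) (5 mol %), ethene (1 atm), toluene, 60 °C; then argon sparge, 80 °C
Reagents that add atoms: ethene, C=C
Why: Enyne metathesis relay: ethene–alkyne cross-metathesis should turn the terminal alkyne into a 2-substituted buta-1,3-diene, whose monosubstituted vinyl end then undergoes ring-closing metathesis with the C8 vinyl group to give the five-membered spiro ring with the C13=C14 alkene and the C16 exocyclic methylene, C8 being unaffected.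

Step 10
Reactants: 19 (1R,4a'R,8a'R)-5',5',8a'-trimethyl-4-methylidene-4a',5',6',7',8',8a'-hexahydro-1'H-spiro[cyclopent-2-ene-1,2'-naphthalene]-1',3'(4'H)-dione
Product: 20 (1R,3'R,4a'R,8a'R)-3'-hydroxy-5',5',8a'-trimethyl-4-methylidene-3',4',4a',5',6',7',8',8a'-octahydro-1'H-spiro[cyclopent-2-ene-1,2'-naphthalen]-1'-one (C7–OH equatorial, syn)
Conditions: NaBH4, MeOH–CH2Cl2, −40 °C
Reagents that add atoms: none
Why: Sodium borohydride reduction should touch only the C7 ketone (C9 is flanked by two quaternary carbons) and deliver hydride axially from the face opposite the axial C14 substituent on C8, giving the equatorial C7 alcohol syn to the C10 methyl, as in the target.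

Step 11
Reactants: 20 (1R,3'R,4a'R,8a'R)-3'-hydroxy-5',5',8a'-trimethyl-4-methylidene-3',4',4a',5',6',7',8',8a'-octahydro-1'H-spiro[cyclopent-2-ene-1,2'-naphthalen]-1'-one
Product: 21 (1R,3'R,4a'R,8a'R)-3'-[(tert-butyldimethylsilyl)oxy]-5',5',8a'-trimethyl-4-methylidene-3',4',4a',5',6',7',8',8a'-octahydro-1'H-spiro[cyclopent-2-ene-1,2'-naphthalen]-1'-one
Conditions: TBSOTf, 2,6-lutidine, CH2Cl2, 0 °C
Reagents that add atoms: tert-butyldimethylsilyl trifluoromethanesulfonate, CC(C)(C)[Si](C)(C)OS(=O)(=O)C(F)(F)F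
Why: Silylation with the silyl triflate protects the hindered secondary alcohol as its TBS ether for the base and oxidant steps that follow.

Step 12
Reactants: 21 (1R,3'R,4a'R,8a'R)-3'-[(tert-butyldimethylsilyl)oxy]-5',5',8a'-trimethyl-4-methylidene-3',4',4a',5',6',7',8',8a'-octahydro-1'H-spiro[cyclopent-2-ene-1,2'-naphthalen]-1'-one; 22 vinylmagnesium bromide
Product: 23 (1R,1'S,3'R,4a'R,8a'R)-3'-[(tert-butyldimethylsilyl)oxy]-1'-ethenyl-5',5',8a'-trimethyl-4-methylidene-3',4',4a',5',6',7',8',8a'-octahydro-1'H-spiro[cyclopent-2-ene-1,2'-naphthalen]-1'-ol (vinyl anti, hydroxyl syn)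
Conditions: 22, CeCl3 (anhydrous), THF, −78 → 0 °C; aq NH4Cl
Reagents that add atoms: none
Why: Organocerium 1,2-addition to the non-enolisable, hindered C9 ketone: attack should come from the face opposite the two axial α-substituents (C10 methyl and C14), which gives the carbinol with vinyl anti to the C10 methyl, the C9 epimer that steps 13 and 14 correct.

Step 13
Reactants: 23 (1R,1'S,3'R,4a'R,8a'R)-3'-[(tert-butyldimethylsilyl)oxy]-1'-ethenyl-5',5',8a'-trimethyl-4-methylidene-3',4',4a',5',6',7',8',8a'-octahydro-1'H-spiro[cyclopent-2-ene-1,2'-naphthalen]-1'-ol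
Product: 25 {2-[(1S,3'R,4a'R,8a'R)-3'-[(tert-butyldimethylsilyl)oxy]-5',5',8a'-trimethyl-4-methylidene-octahydro-1'H-spiro[cyclopent-2-ene-1,2'-naphthalen]-1'-ylidene]ethanesulfinyl}benzene (alkene geometry and sulfur unspecified), via sulfenate ester 24 (not isolated)
Conditions: n-BuLi, THF, −78 °C; PhSCl, −78 → 0 °C
Reagents that add atoms: benzenesulfenyl chloride, ClSc1ccccc1
Why: Mislow–Evans rearrangement: O-sulfenylation of the lithium alkoxide at −78 °C (expected to be faster than addition of the sulfenyl chloride to the diene) gives the allylic sulfenate, which should undergo the [2,3] shift to the primary allylic sulfoxide with an exocyclic C9=C11 alkene, erasing the C9 stereocentre.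

Step 14
Reactants: 25 {2-[(1S,3'R,4a'R,8a'R)-3'-[(tert-butyldimethylsilyl)oxy]-5',5',8a'-trimethyl-4-methylidene-octahydro-1'H-spiro[cyclopent-2-ene-1,2'-naphthalen]-1'-ylidene]ethanesulfinyl}benzene
Product: 27 (1R,1'R,3'R,4a'R,8a'R)-3'-[(tert-butyldimethylsilyl)oxy]-1'-ethenyl-5',5',8a'-trimethyl-4-methylidene-3',4',4a',5',6',7',8',8a'-octahydro-1'H-spiro[cyclopent-2-ene-1,2'-naphthalen]-1'-ol (vinyl syn and equatorial, hydroxyl anti and axial), via epimeric sulfenate 26 (not isolated)
Conditions: P(OMe)3, MeOH, 60 °C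
Reagents that add atoms: none
Why: Reverse Mislow–Evans rearrangement: on warming the sulfoxide equilibrates with the sulfenates, oxygen should return to C9 across the alkene face anti to the axial C10 methyl and C14, and trimethyl phosphite cleaves the S–O bond, so the carbinol with axial hydroxyl and vinyl syn to the C10 methyl should result.

Step 15
Reactants: 27 (1R,1'R,3'R,4a'R,8a'R)-3'-[(tert-butyldimethylsilyl)oxy]-1'-ethenyl-5',5',8a'-trimethyl-4-methylidene-3',4',4a',5',6',7',8',8a'-octahydro-1'H-spiro[cyclopent-2-ene-1,2'-naphthalen]-1'-ol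
Product: 30 (5R,7R,10R,11R,13R)-7-[(tert-butyldimethylsilyl)oxy]-11-hydroxy-8,9-secokaura-8(14),16-dien-9-one, via potassium alkoxide 28 (not isolated), via potassium enolate 29 (not isolated)
Conditions: KH, 18-crown-6, THF, 0 → 25 °C; then 3-phenyl-2-(phenylsulfonyl)oxaziridine, −78 °C; aq NH4Cl
Reagents that add atoms: 3-phenyl-2-(phenylsulfonyl)oxaziridine, O=S(=O)(N1OC1c1ccccc1)c1ccccc1
Why: Anionic oxy-Cope rearrangement with enolate hydroxylation: the potassium alkoxide should undergo the [3,3] shift through a chair transition state cis-fused to ring B (equatorial C9 vinyl gauche to axial C8–C14), which breaks C8–C9, forms C12–C13 on the cyclopentene face turned to C9 (chirality transfer from C8 to C13), gives the E bridgehead alkene C8=C14 and the C9 enolate, and the oxaziridine then hydroxylates C11 on the enolate face turned away from the transannular alkene (11R).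

Step 16
Reactants: 30 (5R,7R,10R,11R,13R)-7-[(tert-butyldimethylsilyl)oxy]-11-hydroxy-8,9-secokaura-8(14),16-dien-9-one
Product: 31 (5R,7R,10R,11S,13R)-7-[(tert-butyldimethylsilyl)oxy]-9-oxo-8,9-secokaura-8(14),16-dien-11-yl acetate
Conditions: PPh3, DIAD, AcOH, toluene, 0 → 25 °C
Reagents that add atoms: acetic acid, CC(=O)O
Why: Mitsunobu reaction: displacement of the oxyphosphonium group α to the ketone by acetate should invert C11 and give the 11S acetate of the target directly.

Step 17
Reactants: 31 (5R,7R,10R,11S,13R)-7-[(tert-butyldimethylsilyl)oxy]-9-oxo-8,9-secokaura-8(14),16-dien-11-yl acetate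
Product: 32 (5R,7R,10R,11S,13R)-7-[(tert-butyldimethylsilyl)oxy]-15-hydroxy-9-oxo-8,9-secokaura-8(14),16-dien-11-yl acetate (C15 unspecified)
Conditions: SeO2 (0.5 equiv), t-BuOOH, CH2Cl2, 25 °C
Reagents that add atoms: tert-butyl hydroperoxide, CC(C)(C)OO
Why: Selenium dioxide allylic hydroxylation (ene reaction then [2,3] shift): C15 is the methylene flanked by both the C8=C14 and the C16=C17 alkenes, and for both the rule CH2 before CH at the more substituted alkene end points to C15, so hydroxylation should occur there (the new carbinol centre is removed in step 18).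

Step 18
Reactants: 32 (5R,7R,10R,11S,13R)-7-[(tert-butyldimethylsilyl)oxy]-15-hydroxy-9-oxo-8,9-secokaura-8(14),16-dien-11-yl acetate
Product: 33 (5R,7R,10R,11S,13R)-7-[(tert-butyldimethylsilyl)oxy]-9,15-dioxo-8,9-secokaura-8(14),16-dien-11-yl acetate
Conditions: Dess–Martin periodinane, NaHCO3, CH2Cl2, 0 °C
Reagents that add atoms: none
Why: Dess–Martin oxidation of the doubly allylic alcohol should give the cross-conjugated dienone under buffered, non-basic conditions that spare the acetate and the silyl ether.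

Step 19
Reactants: 33 (5R,7R,10R,11S,13R)-7-[(tert-butyldimethylsilyl)oxy]-9,15-dioxo-8,9-secokaura-8(14),16-dien-11-yl acetate
Product: 34 (5R,7R,10R,11S,13R)-7-hydroxy-9,15-dioxo-8,9-secokaura-8(14),16-dien-11-yl acetate (CNP0165527.2)
Conditions: HF·pyridine, THF–pyridine, 0 → 25 °C
Reagents that add atoms: none
Why: Buffered fluoride desilylation should free O7 without base, which the α-methylene cyclopentenone and the α-acetoxy ketone would not tolerate.

## Compound list

1 | 3-ethoxy-2-methylcyclohex-2-en-1-one | CCOC1=C(C)C(=O)CCC1 | starting material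
2 | prenylmagnesium chloride, (3-methylbut-2-en-1-yl)magnesium chloride | CC(C)=CC[Mg]Cl | starting material
3 | 3-ethoxy-2-methyl-1-(2-methylbut-3-en-2-yl)cyclohex-2-en-1-ol (chloromagnesium alkoxide in the flask) | CCOC1=C(C)C(O)(C(C)(C)C=C)CCC1 | intermediate (not isolated)
4 | 2-methyl-3-(2-methylbut-3-en-2-yl)cyclohex-2-en-1-one | CC1=C(C(C)(C)C=C)CCCC1=O | intermediate
5 | allyl chloroformate | C=CCOC(Cl)=O | starting material
6 | potassium 2-methyl-3-(2-methylbut-3-en-2-yl)cyclohexa-1,3-dien-1-olate | [K+].[O-]C1=C(C)C(C(C)(C)C=C)=CCC1 | intermediate (not isolated)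
7 | 2-methyl-3-(2-methylbut-3-en-2-yl)cyclohexa-1,3-dien-1-yl prop-2-en-1-yl carbonate | C=CCOC(=O)OC1=C(C)C(C(C)(C)C=C)=CCC1 | intermediate
8 | (2R)-2-methyl-3-(2-methylbut-3-en-2-yl)-2-(prop-2-en-1-yl)cyclohex-3-en-1-one | C=CC[C@@]1(C)C(=O)CCC=C1C(C)(C)C=C | intermediate
9 | (8aR)-5,5,8a-trimethyl-3,5,8,8a-tetrahydronaphthalen-1(2H)-one | O=C1CCC=C2C(C)(C)C=CC[C@@]12C | intermediate (not isolated)
10 | (8aR)-5,5,8a-trimethyl-3,5,6,7,8,8a-hexahydronaphthalen-1(2H)-one | O=C1CCC=C2C(C)(C)CCC[C@@]12C | intermediate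
11 | (8aR)-5,5,8a-trimethyl-6,7,8,8a-tetrahydronaphthalene-1,3(2H,5H)-dione | O=C1CC(=O)C=C2C(C)(C)CCC[C@@]12C | intermediate
12 | (4aR,8aR)-5,5,8a-trimethyl-4a,5,6,7,8,8a-hexahydronaphthalene-1,3(2H,4H)-dione | O=C1CC(=O)C[C@@H]2C(C)(C)CCC[C@@]12C | intermediate
13 | phenyl vinyl sulfoxide | C=CS(=O)c1ccccc1 | starting material
14 | propargyl bromide | C#CCBr | starting material
15 | (4aR,8aR)-5,5,8a-trimethyl-2-[2-(phenylsulfinyl)ethyl]-4a,5,6,7,8,8a-hexahydronaphthalene-1,3(2H,4H)-dione (C2 and sulfur unspecified) | O=C1C(CCS(=O)c3ccccc3)C(=O)C[C@@H]2C(C)(C)CCC[C@@]12C | intermediate (not isolated)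
16 | (2R,4aR,8aR)-5,5,8a-trimethyl-2-[2-(phenylsulfinyl)ethyl]-2-(prop-2-yn-1-yl)-4a,5,6,7,8,8a-hexahydronaphthalene-1,3(2H,4H)-dione (sulfur unspecified) | O=C1[C@](CC#C)(CCS(=O)c3ccccc3)C(=O)C[C@@H]2C(C)(C)CCC[C@@]12C | intermediate
17 | (2R,4aR,8aR)-2-ethenyl-5,5,8a-trimethyl-2-(prop-2-yn-1-yl)-4a,5,6,7,8,8a-hexahydronaphthalene-1,3(2H,4H)-dione | O=C1[C@](CC#C)(C=C)C(=O)C[C@@H]2C(C)(C)CCC[C@@]12C | intermediate
18 | (2R,4aR,8aR)-2-ethenyl-5,5,8a-trimethyl-2-(2-methylidenebut-3-en-1-yl)-4a,5,6,7,8,8a-hexahydronaphthalene-1,3(2H,4H)-dione | O=C1[C@](CC(=C)C=C)(C=C)C(=O)C[C@@H]2C(C)(C)CCC[C@@]12C | intermediate (not isolated)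
19 | (1R,4a'R,8a'R)-5',5',8a'-trimethyl-4-methylidene-4a',5',6',7',8',8a'-hexahydro-1'H-spiro[cyclopent-2-ene-1,2'-naphthalene]-1',3'(4'H)-dione | O=C1[C@@]3(CC(=C)C=C3)C(=O)C[C@@H]2C(C)(C)CCC[C@@]12C | intermediate
20 | (1R,3'R,4a'R,8a'R)-3'-hydroxy-5',5',8a'-trimethyl-4-methylidene-3',4',4a',5',6',7',8',8a'-octahydro-1'H-spiro[cyclopent-2-ene-1,2'-naphthalen]-1'-one | O=C1[C@@]3(CC(=C)C=C3)[C@H](O)C[C@@H]2C(C)(C)CCC[C@@]12C | intermediate
21 | (1R,3'R,4a'R,8a'R)-3'-[(tert-butyldimethylsilyl)oxy]-5',5',8a'-trimethyl-4-methylidene-3',4',4a',5',6',7',8',8a'-octahydro-1'H-spiro[cyclopent-2-ene-1,2'-naphthalen]-1'-one | O=C1[C@@]3(CC(=C)C=C3)[C@H](O[Si](C)(C)C(C)(C)C)C[C@@H]2C(C)(C)CCC[C@@]12C | intermediate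
22 | vinylmagnesium bromide | C=C[Mg]Br | starting material
23 | (1R,1'S,3'R,4a'R,8a'R)-3'-[(tert-butyldimethylsilyl)oxy]-1'-ethenyl-5',5',8a'-trimethyl-4-methylidene-3',4',4a',5',6',7',8',8a'-octahydro-1'H-spiro[cyclopent-2-ene-1,2'-naphthalen]-1'-ol | C=C[C@@]1(O)[C@@]3(CC(=C)C=C3)[C@H](O[Si](C)(C)C(C)(C)C)C[C@@H]2C(C)(C)CCC[C@@]12C | intermediate
24 | O-(phenylsulfanyl) derivative (sulfenate ester) of 23 | C=C[C@@]1(OSc4ccccc4)[C@@]3(CC(=C)C=C3)[C@H](O[Si](C)(C)C(C)(C)C)C[C@@H]2C(C)(C)CCC[C@@]12C | intermediate (not isolated)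
25 | {2-[(1S,3'R,4a'R,8a'R)-3'-[(tert-butyldimethylsilyl)oxy]-5',5',8a'-trimethyl-4-methylidene-octahydro-1'H-spiro[cyclopent-2-ene-1,2'-naphthalen]-1'-ylidene]ethanesulfinyl}benzene (alkene geometry and sulfur unspecified) | O=S(CC=C1[C@@]3(CC(=C)C=C3)[C@H](O[Si](C)(C)C(C)(C)C)C[C@@H]2C(C)(C)CCC[C@@]12C)c4ccccc4 | intermediate
26 | sulfenate ester of 27 (C9 epimer of 24) | C=C[C@]1(OSc4ccccc4)[C@@]3(CC(=C)C=C3)[C@H](O[Si](C)(C)C(C)(C)C)C[C@@H]2C(C)(C)CCC[C@@]12C | intermediate (not isolated)
27 | (1R,1'R,3'R,4a'R,8a'R)-3'-[(tert-butyldimethylsilyl)oxy]-1'-ethenyl-5',5',8a'-trimethyl-4-methylidene-3',4',4a',5',6',7',8',8a'-octahydro-1'H-spiro[cyclopent-2-ene-1,2'-naphthalen]-1'-ol | C=C[C@]1(O)[C@@]3(CC(=C)C=C3)[C@H](O[Si](C)(C)C(C)(C)C)C[C@@H]2C(C)(C)CCC[C@@]12C | intermediate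
28 | potassium alkoxide of 27 | C=C[C@]1([O-])[C@@]3(CC(=C)C=C3)[C@H](O[Si](C)(C)C(C)(C)C)C[C@@H]2C(C)(C)CCC[C@@]12C.[K+] | intermediate (not isolated)
29 | potassium (5R,7R,10R,13R)-7-[(tert-butyldimethylsilyl)oxy]-8,9-secokaura-8(14),9(11),16-trien-9-olate (O trans to C12) | C=C1CC2=C[C@H]1C/C=C(/[O-])[C@]1(C)CCCC(C)(C)[C@H]1C[C@H]2O[Si](C)(C)C(C)(C)C.[K+] | intermediate (not isolated)
30 | (5R,7R,10R,11R,13R)-7-[(tert-butyldimethylsilyl)oxy]-11-hydroxy-8,9-secokaura-8(14),16-dien-9-one | C=C1CC2=C[C@H]1C[C@@H](O)C(=O)[C@]1(C)CCCC(C)(C)[C@H]1C[C@H]2O[Si](C)(C)C(C)(C)C | intermediate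
31 | (5R,7R,10R,11S,13R)-7-[(tert-butyldimethylsilyl)oxy]-9-oxo-8,9-secokaura-8(14),16-dien-11-yl acetate | C=C1CC2=C[C@H]1C[C@H](OC(C)=O)C(=O)[C@]1(C)CCCC(C)(C)[C@H]1C[C@H]2O[Si](C)(C)C(C)(C)C | intermediate
32 | (5R,7R,10R,11S,13R)-7-[(tert-butyldimethylsilyl)oxy]-15-hydroxy-9-oxo-8,9-secokaura-8(14),16-dien-11-yl acetate (C15 unspecified) | C=C1C(O)C2=C[C@H]1C[C@H](OC(C)=O)C(=O)[C@]1(C)CCCC(C)(C)[C@H]1C[C@H]2O[Si](C)(C)C(C)(C)C | intermediate
33 | (5R,7R,10R,11S,13R)-7-[(tert-butyldimethylsilyl)oxy]-9,15-dioxo-8,9-secokaura-8(14),16-dien-11-yl acetate | C=C1C(=O)C2=C[C@H]1C[C@H](OC(C)=O)C(=O)[C@]1(C)CCCC(C)(C)[C@H]1C[C@H]2O[Si](C)(C)C(C)(C)C | intermediate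
34 | (5R,7R,10R,11S,13R)-7-hydroxy-9,15-dioxo-8,9-secokaura-8(14),16-dien-11-yl acetate (CNP0165527.2) | C=C1C(=O)C2=C[C@H]1C[C@H](OC(C)=O)C(=O)[C@]1(C)CCCC(C)(C)[C@H]1C[C@H]2O | target

## Step count and risks

Total step count: 19. Longest linear sequence: 19 steps (fully linear from 1).

Steps most likely to fail:

1. Step 15. The [3,3] shift may stall if the cis-fused chair transition state is not reached, or be outrun by fragmentation to a tethered enone and allyl anion that reclose without stereocontrol; the enolate may also be hydroxylated with poor facial selectivity. The fallback sets out from 19 and comes back at 30.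
 - The C7 ketone of 19 is masked in situ as its lithium enolate (LiN(SiMe3)2, THF, −78 °C), vinylmagnesium bromide with CeCl3 adds to C9, and a cold acetic acid quench should give the 9-hydroxy-9-vinyl 7-ketone F1.
 - Catalytic DBU (THF, 0 °C) then triggers retro-aldol cleavage of C8–C9, since the C9 alkoxide is β to the C7 ketone. The tethered trienolate closes onto the vinyl ketone by intramolecular vinylogous Michael addition at C13 to give the bicyclic ene-dione F2; this path is independent of the C9 configuration and needs no pericyclic geometry, but C13 is then set only by the conformation of the ring closure.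
 - Luche reduction (NaBH4, CeCl3·7H2O, MeOH, −78 °C) of the conjugated C7 ketone gives the allylic alcohol F3, and TBSOTf with 2,6-lutidine gives the silyl ether F4.
 - LiN(SiMe3)2 followed by the oxaziridine hydroxylates C11, the only enolisable position of the C9 ketone, to reach 30.

2. Step 14 (with step 13). Oxygen may return to C9 with poor facial selectivity, or the sulfenyl chloride may add to the diene instead of the alkoxide. The fallback sets out from 23 and comes back at 27.
 - Babler–Dauben oxidative transposition (pyridinium chlorochromate [C5H5NH][CrO3Cl], CH2Cl2) gives the exocyclic enal F5.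
 - Weitz–Scheffer epoxidation (H2O2, NaOH, MeOH, 0 °C) attacks only this electron-poor alkene, from the face anti to the C10 methyl, and gives the spiro epoxy aldehyde F6.
 - Wharton rearrangement (N2H4·H2O, AcOH, MeOH) turns F6 into 27, the oxygen staying on C9.

3. Step 3. The allylation may proceed with low enantioselectivity, may go to the γ-carbon, or the product may drift to the conjugated isomer by Cope shift. The fallback sets out from 1 and comes back at 8.
 - Acid hydrolysis of 1 gives 2-methylcyclohexane-1,3-dione F7, and C-allylation (allyl acetate, Pd(PPh3)4, THF) gives 2-allyl-2-methylcyclohexane-1,3-dione F8.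
 - Desymmetrising reduction with baker's yeast gives the known (2S,3S)-3-hydroxy-2-methyl-2-(prop-2-en-1-yl)cyclohexan-1-one F9, which fixes C10 enzymatically.
 - Prenylmagnesium chloride (2.2 equiv) adds to the remaining ketone through its γ-carbon to give the diol F10, and Dess–Martin oxidation of the secondary alcohol gives the hydroxy ketone F11.
 - Dehydration of the tertiary alcohol with Burgess reagent can only go towards C6 and gives 8.

Further compounds
F1 | step 15 | (1S,1'S,4a'R,8a'R)-1'-ethenyl-1'-hydroxy-5',5',8a'-trimethyl-4-methylidene-octahydro-3'H-spiro[cyclopent-2-ene-1,2'-naphthalen]-3'-one | C=C[C@@]1(O)[C@@]3(CC(=C)C=C3)C(=O)C[C@@H]2C(C)(C)CCC[C@@]12C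
F2 | step 15 | (5R,10R,13R)-8,9-secokaura-8(14),16-diene-7,9-dione | C=C1CC2=C[C@H]1CCC(=O)[C@]1(C)CCCC(C)(C)[C@H]1CC2=O
F3 | step 15 | (5R,7R,10R,13R)-7-hydroxy-8,9-secokaura-8(14),16-dien-9-one | C=C1CC2=C[C@H]1CCC(=O)[C@]1(C)CCCC(C)(C)[C@H]1C[C@H]2O
F4 | step 15 | (5R,7R,10R,13R)-7-[(tert-butyldimethylsilyl)oxy]-8,9-secokaura-8(14),16-dien-9-one | C=C1CC2=C[C@H]1CCC(=O)[C@]1(C)CCCC(C)(C)[C@H]1C[C@H]2O[Si](C)(C)C(C)(C)C
F5 | step 14 | 2-[(1S,3'R,4a'R,8a'R)-3'-[(tert-butyldimethylsilyl)oxy]-5',5',8a'-trimethyl-4-methylidene-octahydro-1'H-spiro[cyclopent-2-ene-1,2'-naphthalen]-1'-ylidene]acetaldehyde | O=CC=C1[C@@]3(CC(=C)C=C3)[C@H](O[Si](C)(C)C(C)(C)C)C[C@@H]2C(C)(C)CCC[C@@]12C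
F6 | step 14 | spiro epoxy aldehyde of F5 (oxirane on C9 and C11, oxygen anti to the C10 methyl, C11 unspecified) | O=CC1O[C@]14[C@@]3(CC(=C)C=C3)[C@H](O[Si](C)(C)C(C)(C)C)C[C@@H]2C(C)(C)CCC[C@@]42C
F7 | step 3 | 2-methylcyclohexane-1,3-dione | CC1C(=O)CCCC1=O
F8 | step 3 | 2-methyl-2-(prop-2-en-1-yl)cyclohexane-1,3-dione | C=CCC1(C)C(=O)CCCC1=O
F9 | step 3 | (2S,3S)-3-hydroxy-2-methyl-2-(prop-2-en-1-yl)cyclohexan-1-one | C=CC[C@@]1(C)[C@@H](O)CCCC1=O
F10 | step 3 | (2S,3S)-2-methyl-1-(2-methylbut-3-en-2-yl)-2-(prop-2-en-1-yl)cyclohexane-1,3-diol (C1 unspecified) | C=CC[C@@]1(C)[C@@H](O)CCCC1(O)C(C)(C)C=C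
F11 | step 3 | (2R)-3-hydroxy-2-methyl-3-(2-methylbut-3-en-2-yl)-2-(prop-2-en-1-yl)cyclohexan-1-one (C3 unspecified) | C=CC[C@@]1(C)C(=O)CCCC1(O)C(C)(C)C=C
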